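**Retrosynthetic overview**
- Target ⇒ (R)-5,7-dihydroxy-4-phenyl-dihydrocoumarin + 3-(4-hydroxyphenyl)propanoic acid: the aryl ketone goes on last by Friedel–Crafts acylation at C8, the position ortho/para to the two free hydroxyls.
- Lactone ⇒ open-chain tert-butyl (R)-3-aryl-3-phenylpropanoate. The lactone is the only ring formed in the route (step 3); all three benzene rings are bought.
- Key disconnection C4–C4a: the cinnamate β-carbon is used as a carbon nucleophile (β-boryl ester, a boron homoenolate) and the phloroglucinol carbon as an electrophile (para-phenolate oxidised by Ph3BiF2), joined by a stereoretentive shift from boron to carbon.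
- Stereocentre ⇒ CuCl/chiral bisphosphine β-borylation of tert-butyl cinnamate, carried through with retention.

Assumption: 4-bromo-3,5-dimethoxyphenol is bought as a catalogue compound (if it has to be made, NBS bromination of 3,5-dimethoxyphenol adds one step).

**Step 1**
Reactants: 1 tert-butyl (2E)-3-phenylprop-2-enoate (tert-butyl cinnamate); 2 bis(pinacolato)diboron
Product: 3 tert-butyl (3R)-3-phenyl-3-(4,4,5,5-tetramethyl-1,3,2-dioxaborolan-2-yl)propanoate
Conditions: CuCl (3 mol%), NaOtBu (6 mol%), (S)-1-[(R)-2-(diphenylphosphino)ferrocenyl]ethyldicyclohexylphosphine (4 mol%), MeOH (2 equiv), THF, rt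
Reagents that add atoms: none
Why: Asymmetric conjugate borylation of an enoate by a chiral bisphosphine–CuBpin species of monovalent copper, with MeOH protonating the copper enolate: boryl transfer to one face of the β-carbon sets C3 as R (typically 90–95% ee) and turns this normally electrophilic carbon into a configurationally stable carbon nucleophile; the sense of induction is checked once by NaBO3 oxidation to the known β-hydroxy ester, and the mirror-image ligand is taken if it is opposite.

**Step 2**
Reactants: 3 tert-butyl (3R)-3-phenyl-3-(4,4,5,5-tetramethyl-1,3,2-dioxaborolan-2-yl)propanoate; 4 4-bromo-3,5-dimethoxyphenol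
Product: 8 tert-butyl (3R)-3-(4-hydroxy-2,6-dimethoxyphenyl)-3-phenylpropanoate, via aryllithium 5 (not isolated), via boronate complex 6 (not isolated), via dienone 7 (not isolated)
Conditions: 4 (1.2 equiv), n-BuLi (1.2 equiv) then t-BuLi (2.4 equiv), THF, −78 °C; 3, −78 °C to rt; Ph3BiF2 (1.5 equiv), rt; H2O
Reagents that add atoms: none
Why: Proposed new method: extension of the known stereospecific, transition-metal-free coupling of para-lithiated phenolates with secondary boronic esters (1,2-metallate rearrangement of an aryl boronate complex, Zweifel/Matteson family) to a phenolate flanked by two methoxy groups and to a β-boryl ester; aryllithium 5 adds to boron faster than to the tert-butyl ester to give 6, Ph3BiF2 (pentavalent bismuth) binds the phenoxide oxygen and its reduction to Ph3Bi makes the boron-bearing ring carbon electrophilic, the benzylic carbon shifts from boron to that carbon with retention to give dienone 7, and fluoride-assisted loss of boron restores the arene, so the stereocentre of 3 is carried into 8 unchanged (R, because the new aryl group outranks phenyl).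

**Step 3**
Reactants: 8 tert-butyl (3R)-3-(4-hydroxy-2,6-dimethoxyphenyl)-3-phenylpropanoate
Product: 10 (4R)-5,7-dihydroxy-4-phenyl-3,4-dihydro-2H-chromen-2-one, via trihydroxy acid 9 (not isolated)
Conditions: BBr3 (5 equiv), CH2Cl2, −78 °C to rt; H2O; then p-TsOH (cat.), PhMe, 80 °C
Reagents that add atoms: none
Why: Lewis-acid ether cleavage (BBr3 demethylation) that also removes the tert-butyl ester, followed by acid-catalysed lactonisation of 9 onto one of its two equivalent ortho hydroxyls, so only one six-membered lactone can form; C4 carries no acidic or ionisable bond and keeps its R configuration.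

**Step 4**
Reactants: 10 (4R)-5,7-dihydroxy-4-phenyl-3,4-dihydro-2H-chromen-2-one; 11 3-(4-hydroxyphenyl)propanoic acid
Product: 12 (4R)-5,7-dihydroxy-8-[3-(4-hydroxyphenyl)propanoyl]-4-phenyl-3,4-dihydro-2H-chromen-2-one
Conditions: 11 (1.2 equiv), BF3·OEt2 (as solvent), 70 °C; then H2O
Reagents that add atoms: none
Why: Friedel–Crafts C-acylation of a phloroglucinol-type ring with a free carboxylic acid in BF3·OEt2 (the classical dihydrochalcone synthesis): C8 is ortho to the 7-OH and para to the 5-OH (the reactive 4-position of a resorcinol) while C6 sits between the two hydroxyls (the sluggish 2-position), so the 8-acyl product should dominate and the minor 6-acyl isomer is removed by chromatography; no stereocentre is made or touched.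

**Compound list**
1 | tert-butyl (2E)-3-phenylprop-2-enoate | CC(C)(C)OC(=O)/C=C/c1ccccc1 | starting material
2 | bis(pinacolato)diboron | CC1(C)OB(OC1(C)C)B1OC(C)(C)C(C)(C)O1 | starting material
3 | tert-butyl (3R)-3-phenyl-3-(4,4,5,5-tetramethyl-1,3,2-dioxaborolan-2-yl)propanoate | CC(C)(C)OC(=O)C[C@H](c1ccccc1)B1OC(C)(C)C(C)(C)O1 | intermediate
4 | 4-bromo-3,5-dimethoxyphenol | COc1cc(O)cc(OC)c1Br | starting material
5 | lithium 4-lithio-3,5-dimethoxyphenolate | [Li]Oc1cc(OC)c([Li])c(OC)c1 | intermediate
6 | lithium [(1R)-3-tert-butoxy-3-oxo-1-phenylpropyl](4-lithiooxy-2,6-dimethoxyphenyl)(pinacolato)borate | [Li+].CC(C)(C)OC(=O)C[C@H](c1ccccc1)[B-]1(OC(C)(C)C(C)(C)O1)c1c(OC)cc(O[Li])cc1OC | intermediate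
7 | tert-butyl (3S)-3-[2,6-dimethoxy-4-oxo-1-(4,4,5,5-tetramethyl-1,3,2-dioxaborolan-2-yl)cyclohexa-2,5-dien-1-yl]-3-phenylpropanoate (same spatial arrangement as 3; the descriptor changes only because of ranking) | CC(C)(C)OC(=O)C[C@H](c1ccccc1)C1(B2OC(C)(C)C(C)(C)O2)C(OC)=CC(=O)C=C1OC | intermediate
8 | tert-butyl (3R)-3-(4-hydroxy-2,6-dimethoxyphenyl)-3-phenylpropanoate | CC(C)(C)OC(=O)C[C@H](c1ccccc1)c1c(OC)cc(O)cc1OC | intermediate
9 | (3R)-3-phenyl-3-(2,4,6-trihydroxyphenyl)propanoic acid | OC(=O)C[C@H](c1ccccc1)c1c(O)cc(O)cc1O | intermediate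
10 | (4R)-5,7-dihydroxy-4-phenyl-3,4-dihydro-2H-chromen-2-one | O=C1C[C@H](c2ccccc2)c2c(O)cc(O)cc2O1 | intermediate
11 | 3-(4-hydroxyphenyl)propanoic acid | OC(=O)CCc1ccc(O)cc1 | starting material
12 | (4R)-5,7-dihydroxy-8-[3-(4-hydroxyphenyl)propanoyl]-4-phenyl-3,4-dihydro-2H-chromen-2-one | O=C1C[C@H](c2ccccc2)c2c(O)cc(O)c(C(=O)CCc3ccc(O)cc3)c2O1 | target

**Totals**
Total step count: 4. Longest linear sequence: 4 (1 → 3 → 8 → 10 → 12).

**Steps most likely to fail, with fallbacks**

Step 2 (key coupling). The doubly ortho-substituted aryllithium may add poorly to the secondary benzylic boronic ester, or the shift may lose out to oxygen migration or to phenylation of the phenolate by the bismuth reagent. The fallback sets out from 2 and comes back at 10. It swaps the roles of the two aryl groups so that the hindered ring sits on the boron partner and the electrophile is unhindered PhI. Horner–Wadsworth–Emmons reaction of 2,4,6-trimethoxybenzaldehyde with tert-butyl diethylphosphonoacetate (NaH, THF) gives tert-butyl (2E)-3-(2,4,6-trimethoxyphenyl)prop-2-enoate F1. Borylation of F1 with 2 under the step 1 conditions, but with the mirror-image ligand, gives tert-butyl (3S)-3-(4,4,5,5-tetramethyl-1,3,2-dioxaborolan-2-yl)-3-(2,4,6-trimethoxyphenyl)propanoate F2. A stereoretentive Suzuki–Miyaura coupling of F2 with PhI (Pd2(dba)3, PPh3, Ag2O, K2CO3, DME, 85 °C) gives tert-butyl (3R)-3-phenyl-3-(2,4,6-trimethoxyphenyl)propanoate F3. BBr3 followed by p-TsOH, as in step 3, converts F3 into 10. If the coupling turns out to invert, the other ligand enantiomer is used in the borylation.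

Step 4 (regiochemistry of acylation, C8 against C6, and possible loss of ee in hot Lewis acid). The fallback sets out from 8 and comes back at 12. It acylates before the ring is closed, when the two free positions of the aryl ring are still equivalent. Heating 8 and 11 in BF3·OEt2 (60 °C, the tert-butyl ester is lost) gives (3R)-3-{4-hydroxy-3-[3-(4-hydroxyphenyl)propanoyl]-2,6-dimethoxyphenyl}-3-phenylpropanoic acid F4 as a single regioisomer. BCl3 (CH2Cl2, −78 to 0 °C) cleaves only the methyl ether ortho to the new ketone (chelation control), and the acid can then lactonise only onto that hydroxyl (p-TsOH, PhMe, 80 °C) to give (4R)-7-hydroxy-8-[3-(4-hydroxyphenyl)propanoyl]-5-methoxy-4-phenyl-3,4-dihydro-2H-chromen-2-one F5. BBr3 (CH2Cl2, −78 to 0 °C) removes the last methyl ether and gives 12.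

Step 1 (the ee of about 90–95% is the ceiling for the whole route; one recrystallisation of 10 is the first remedy). The fallback sets out from 2 and comes back at 3. It sets the stereocentre by hydride delivery instead of boryl delivery. Phenylacetylene (n-BuLi, then Boc2O, THF, −78 °C) gives tert-butyl 3-phenylprop-2-ynoate F6. Syn-borylation of F6 with 2 (CuCl, NaOtBu, Xantphos, MeOH, THF, rt) gives tert-butyl (2Z)-3-phenyl-3-(4,4,5,5-tetramethyl-1,3,2-dioxaborolan-2-yl)prop-2-enoate F7. Asymmetric conjugate reduction of F7 (CuCl, NaOtBu, the chiral ferrocenyl bisphosphine of step 1 in the enantiomer that gives R, PMHS, t-BuOH, PhMe, 0 °C) gives 3.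

**Further compounds**
F1 | step 2 | tert-butyl (2E)-3-(2,4,6-trimethoxyphenyl)prop-2-enoate | CC(C)(C)OC(=O)/C=C/c1c(OC)cc(OC)cc1OC
F2 | step 2 | tert-butyl (3S)-3-(4,4,5,5-tetramethyl-1,3,2-dioxaborolan-2-yl)-3-(2,4,6-trimethoxyphenyl)propanoate | CC(C)(C)OC(=O)C[C@H](B1OC(C)(C)C(C)(C)O1)c1c(OC)cc(OC)cc1OC
F3 | step 2 | tert-butyl (3R)-3-phenyl-3-(2,4,6-trimethoxyphenyl)propanoate | CC(C)(C)OC(=O)C[C@H](c1ccccc1)c1c(OC)cc(OC)cc1OC
F4 | step 4 | (3R)-3-{4-hydroxy-3-[3-(4-hydroxyphenyl)propanoyl]-2,6-dimethoxyphenyl}-3-phenylpropanoic acid | OC(=O)C[C@H](c1ccccc1)c1c(OC)cc(O)c(C(=O)CCc2ccc(O)cc2)c1OC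
F5 | step 4 | (4R)-7-hydroxy-8-[3-(4-hydroxyphenyl)propanoyl]-5-methoxy-4-phenyl-3,4-dihydro-2H-chromen-2-one | O=C1C[C@H](c2ccccc2)c2c(OC)cc(O)c(C(=O)CCc3ccc(O)cc3)c2O1
F6 | step 1 | tert-butyl 3-phenylprop-2-ynoate | CC(C)(C)OC(=O)C#Cc1ccccc1
F7 | step 1 | tert-butyl (2Z)-3-phenyl-3-(4,4,5,5-tetramethyl-1,3,2-dioxaborolan-2-yl)prop-2-enoate | CC(C)(C)OC(=O)/C=C(\c1ccccc1)B1OC(C)(C)C(C)(C)O1
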